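**Retrosynthetic overview**
1. Ring numbering: C1 = ring ketone next to the carbinol, C2 = acyl-bearing carbon, C3 = enol carbon, C4 and C5 = CH2, C6 = (S)-CH(OH). Key disconnection: ring bond C2–C3, cut in the retro-Claisen sense with the oxygen on C6 returned to C3, which turns the target into an isomeric open-chain 1,3-diketone hanging on a gamma-lactone.
2. Enabling feature: the C6 oxygen and C3 are 1,4-related (O–C6–C5–C4–C3), so they fit into a five-membered lactone ring that is absent from the target. C1, C6, C5, C4 and C3 with that oxygen are exactly the lactone of (S)-2-hydroxyglutaric acid (chiral pool), and C2 is the only carbon flanked by two ketones (C1 and the exocyclic acyl C=O), hence the only acidic, nucleophilic carbon.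
3. The lactone carries the stereocentre, masks the hydroxyl and activates C3. In the last step the diketonate carbon C2 attacks the lactone carbonyl, so the temporary ring opens as the carbocycle closes and the free (S)-carbinol appears without protecting groups.
4. The diketo lactone comes from a crossed Claisen acylation of (15E)-heptadec-15-en-2-one with (S)-5-oxooxolane-2-carbonyl chloride. The ketone comes from 11-bromoundecan-1-ol by propynylation, sodium–ammonia reduction (E-alkene), bromination and acetone hydrazone alkylation.
5. Order of rings: the temporary five-membered lactone is present from the start; the six-membered carbocycle is formed last, in the step that destroys the lactone.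

Key step: step 7

Remark: the 2-acylcyclohexane-1,3-dione unit of the target is a set of rapidly interconverting enol tautomers of one compound; the endocyclic enol of the given structure is used to represent it.

**Step 1**
Reactants: 1 11-bromoundecan-1-ol; 2 1-propynyllithium
Product: 3 tetradec-12-yn-1-ol
Conditions: 2 (2.5 equiv), THF–DMPU, −20 °C to rt; then H2O
Reagents that add atoms: none
Why: SN2 alkylation of a lithium acetylide by the primary bromide in a dipolar cosolvent should work because the first equivalent of 2 only deprotonates the hydroxyl and the resulting lithium alkoxide is a far poorer nucleophile than the acetylide.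

**Step 2**
Reactants: 3 tetradec-12-yn-1-ol
Product: 4 (12E)-tetradec-12-en-1-ol
Conditions: Na (4 equiv), NH3 (l)–THF, −33 °C; then solid NH4Cl
Reagents that add atoms: none
Why: Dissolving-metal reduction of an internal alkyne runs through the trans vinyl radical anion and vinyl anion and should therefore set the E double bond, with the alkoxide and the isolated product alkene inert.

**Step 3**
Reactants: 4 (12E)-tetradec-12-en-1-ol
Product: 5 (2E)-14-bromotetradec-2-ene
Conditions: CBr4, PPh3, CH2Cl2, 0 °C
Reagents that add atoms: carbon tetrabromide, BrC(Br)(Br)Br
Why: Appel bromination displaces the alkoxyphosphonium group by bromide at the primary carbon under neutral conditions that should leave the E-alkene untouched.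

**Step 4**
Reactants: 5 (2E)-14-bromotetradec-2-ene; 6 propan-2-one dimethylhydrazone (acetone N,N-dimethylhydrazone)
Product: 8 (15E)-heptadec-15-en-2-one, via dimethylhydrazone 7 (not isolated)
Conditions: 6, LiN(iPr)2, THF, 0 °C; then 5, 0 °C to rt; then aq. oxalic acid, Et2O, rt
Reagents that add atoms: water, O
Why: Azaenolate alkylation of a ketone dimethylhydrazone (the acetone equivalent) should give clean monoalkylation at the methyl carbon with a primary bromide, and mild acidic hydrolysis of the C=N bond then frees the methyl ketone without touching the alkene.

**Step 5**
Reactants: 9 (2S)-5-oxooxolane-2-carboxylic acid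
Product: 10 (2S)-5-oxooxolane-2-carbonyl chloride
Conditions: (COCl)2, DMF (cat.), CH2Cl2, 0 °C to rt; evaporation, used crude
Reagents that add atoms: oxalyl chloride, O=C(Cl)C(=O)Cl
Why: DMF-catalysed (Vilsmeier-type) conversion of the acid into its chloride involves no base, so the lactone and the oxygen-bearing stereocentre should be carried through unchanged.

**Step 6**
Reactants: 8 (15E)-heptadec-15-en-2-one; 10 (2S)-5-oxooxolane-2-carbonyl chloride
Product: 11 (5S)-5-[(16E)-3-oxooctadec-16-enoyl]oxolan-2-one
Conditions: 8 (2 equiv), LiN(SiMe3)2 (2 equiv), THF, −78 °C; then 10 (1 equiv), −78 °C; AcOH quench at −78 °C; excess 8 recovered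
Reagents that add atoms: none
Why: In this crossed Claisen acylation the kinetic lithium enolate (methyl side) of 8 should attack the acid chloride far faster than the lactone carbonyl at −78 °C, and the second equivalent of enolate converts the product at once into its lithium diketonate, which stops further acylation and shields the neighbouring stereocentre from enolisation.

**Step 7**
Reactants: 11 (5S)-5-[(16E)-3-oxooctadec-16-enoyl]oxolan-2-one
Product: 12 (6S)-2-[(14E)-hexadec-14-enoyl]-3,6-dihydroxycyclohex-2-en-1-one
Conditions: KOtBu (1.0 equiv), THF (0.02 M), 0 °C to 40 °C; then 1 M HCl to pH 2
Reagents that add atoms: none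
Why: KOtBu removes a proton from the only doubly activated carbon (the CH2 between the two ketones, pKa about 9), and the diketonate carbon adds to the lactone carbonyl five atoms away to give the alkoxide of a 7-oxabicyclo[2.2.1]heptane hemiketal, which collapses by cleavage of the ring C–O bond, so the lactone opens as the carbocycle closes; the liberated alkoxide is protonated by the new, strongly acidic triketone C–H (pKa about 4), which makes the potassium trionate the thermodynamic sink of this isomerisation. The closest known reaction types are the Dieckmann-type intramolecular Claisen condensation of 5-oxo and 5,7-dioxo esters to cyclohexane-1,3-diones (polyketide-type Claisen cyclisation) and the base-induced rearrangement of keto lactones and enol lactones to cyclic 1,3-diones. The six-membered ring closes in the 6-(enolexo)-exo-trig mode, the diketonate reacting through the enolate form whose C=C lies outside the forming ring. No new stereocentre is formed: the carbinol centre comes unchanged from 9, its C–O bond is never broken (only the acyl–oxygen bond is cleaved), and its hydrogen should stay in place because substrate and product are both monoanions and one equivalent of base cannot deprotonate them a second time. The step needs C- over O-acylation and reaction at the central carbon only: O-attack would give a strained enol lactone that forms reversibly and is itself an acyl donor towards the same carbon, no other carbon of the diketonate is nucleophilic, and high dilution suppresses intermolecular Claisen reaction.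

**Compound list**
1 | 11-bromoundecan-1-ol | OCCCCCCCCCCCBr | starting material
2 | 1-propynyllithium | [Li]C#CC | starting material
3 | tetradec-12-yn-1-ol | CC#CCCCCCCCCCCCO | intermediate
4 | (12E)-tetradec-12-en-1-ol | C/C=C/CCCCCCCCCCCO | intermediate
5 | (2E)-14-bromotetradec-2-ene | C/C=C/CCCCCCCCCCCBr | intermediate
6 | propan-2-one dimethylhydrazone (acetone N,N-dimethylhydrazone) | CC(C)=NN(C)C | starting material
7 | (15E)-heptadec-15-en-2-one N,N-dimethylhydrazone | C/C=C/CCCCCCCCCCCCC(C)=NN(C)C | intermediate
8 | (15E)-heptadec-15-en-2-one | C/C=C/CCCCCCCCCCCCC(C)=O | intermediate
9 | (2S)-5-oxooxolane-2-carboxylic acid | O=C(O)[C@@H]1CCC(=O)O1 | starting material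
10 | (2S)-5-oxooxolane-2-carbonyl chloride | O=C(Cl)[C@@H]1CCC(=O)O1 | intermediate
11 | (5S)-5-[(16E)-3-oxooctadec-16-enoyl]oxolan-2-one | C/C=C/CCCCCCCCCCCCC(=O)CC(=O)[C@@H]1CCC(=O)O1 | intermediate
12 | (6S)-2-[(14E)-hexadec-14-enoyl]-3,6-dihydroxycyclohex-2-en-1-one | C/C=C/CCCCCCCCCCCCC(=O)C1=C(O)CC[C@H](O)C1=O | target

**Step count and risks**
Total steps: 7. Longest linear sequence: 6 (steps 1, 2, 3, 4, 6, 7); step 5 is a one-step side branch.

Most likely to fail, in this order:

Step 7. The diketonate carbon has to reach the lactone carbonyl through a strained, oxygen-bridged bicyclic transition state. The closure may therefore be slow, which would give time for intermolecular acyl transfer or for base-induced loss of configuration at the carbinol carbon. The fallback gives up the acyl transfer on the intact lactone, cleaves the temporary ring first with an external nucleophile and closes the open chain. It sets out from 11: NaOMe (2 equiv) in MeOH–THF at 0 °C to 40 °C should transesterify the lactone to methyl (4S,20E)-4-hydroxy-5,7-dioxodocos-20-enoate F1, present as its sodium diketonate and not isolated. F1 should then cyclise as an ordinary open-chain Dieckmann-type Claisen condensation with loss of methoxide through an unstrained monocyclic transition state. Acidification returns the route at 12.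

Step 6. The enolate acylation may suffer from partial O-acylation, equilibration of the kinetic enolate to the internal one, attack at the lactone carbonyl, or ketene formation from the acid chloride with erosion of configuration. The fallback replaces the basic enolate by a neutral, Lewis-acid-mediated acylation in 1:1 stoichiometry. It sets out from 8: LiN(iPr)2 and Me3SiCl in THF at −78 °C should give the kinetic silyl enol ether (15E)-2-(trimethylsilyloxy)heptadeca-1,15-diene F2. F2 is then acylated with 10 under TiCl4 in CH2Cl2 at −78 °C (silyl enol ether acylation, chlorotrimethylsilane lost), and the route is rejoined at 11.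

Step 1. The lithium alkoxide of the bromo alcohol may compete with the acetylide (intermolecular ether formation), HBr may be eliminated from the bromide, and the long-chain alkoxide may precipitate and stall the alkylation. The fallback is a protecting-group version that sets out from 1. 3,4-Dihydro-2H-pyran with pyridinium p-toluenesulfonate (cat.) in CH2Cl2 should give 2-[(11-bromoundecyl)oxy]oxane F3. Alkylation with 2 (1.2 equiv, THF–DMPU) gives 2-(tetradec-12-yn-1-yloxy)oxane F4. Acetal exchange with pyridinium p-toluenesulfonate in MeOH rejoins the route at 3.

**Further compounds**
F1 | step 7 | methyl (4S,20E)-4-hydroxy-5,7-dioxodocos-20-enoate | C/C=C/CCCCCCCCCCCCC(=O)CC(=O)[C@@H](O)CCC(=O)OC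
F2 | step 6 | (15E)-2-(trimethylsilyloxy)heptadeca-1,15-diene | C/C=C/CCCCCCCCCCCCC(=C)O[Si](C)(C)C
F3 | step 1 | 2-[(11-bromoundecyl)oxy]oxane | BrCCCCCCCCCCCOC1CCCCO1
F4 | step 1 | 2-(tetradec-12-yn-1-yloxy)oxane | CC#CCCCCCCCCCCCOC1CCCCO1
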